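**Plan**

- Unit 1 is the 4'-methoxyflavanone half (O1, C2–C8a; rings A, C, B). Unit 2 is the 4'''-hydroxyflavanone half (O1'', C2''–C8a''; rings A'', C'', B'').
- Retrosynthetic cuts, in order: the five O–benzyl bonds; the C3''–H configuration; ring C'' at C2''–C3'' and O1''–C8a'' (aldehyde 16 + fluoro ketone 15); ring C at C2–C3 and O1–C8a (aldehyde 10 + diketone 9); the C3–C3'' bond of 9 (methyl ketone 6 + bromo ketone 8, both from aryl bromide 3).
- Forward: the two A-ring ketones are joined at C3–C3'' to give the C4–C3–C3''–C4'' chain (9); ring C is made by aldol, then SNAr (steps 6–7); ring C'' is made in one flask by aldol/SNAr (step 8); C3'' is equilibrated and the benzyl groups are removed.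
- Enabling feature: the C4'' ketone of 15 is flanked by the C3'' methylene and by ring A'', whose carbon C8a'' carries fluorine ortho to the acyl group. The ketone makes C3''–H enolisable and takes up the charge when the aldolate oxygen adds to C8a''.
- Stereochemistry: C2 and C2'' (both S) come from Ipc2B-controlled attack on the aldehyde Si face (reagent control, in step 8 reinforced by C2/C3 of unit 1). C3 and C3'' (both R) come from base equilibration to the diequatorial 2,3-trans rings.

Key step: step 8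

Assumption: 5-fluorobenzene-1,3-diol (1) and N-methoxy-N-methylacetamide (4) are taken as catalogue compounds. The facial sense of the Ipc2B aldol in step 6 (reagent from (+)-α-pinene attacks the aldehyde Si face) is taken from the chair model for Z-enol borinates; if a trial aldol shows the opposite sense, the reagent from (−)-α-pinene replaces it in that step. For step 8 the reagent enantiomer is not assigned in advance but settled by its own trial aldol.

**Step 1**
Reactants: 1 5-fluorobenzene-1,3-diol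
Product: 2 1,3-bis(benzyloxy)-5-fluorobenzene
Conditions: BnBr (2.2 equiv), K2CO3, DMF, rt → 60 °C
Reagents that add atoms: benzyl bromide, BrCc1ccccc1
Why: Williamson ether synthesis on both phenols, with the unactivated aryl fluoride untouched.

**Step 2**
Reactants: 2 1,3-bis(benzyloxy)-5-fluorobenzene
Product: 3 1,5-bis(benzyloxy)-2-bromo-3-fluorobenzene
Conditions: NBS (1.0 equiv), MeCN, 0 °C → rt
Reagents that add atoms: N-bromosuccinimide, O=C1CCC(=O)N1Br
Why: Electrophilic aromatic bromination should occur at the position flanked by fluorine and one benzyloxy group (para to the other benzyloxy group), which is less hindered than the position between the two benzyloxy groups.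

**Step 3**
Reactants: 3 1,5-bis(benzyloxy)-2-bromo-3-fluorobenzene; 4 N-methoxy-N-methylacetamide
Product: 6 1-[2,4-bis(benzyloxy)-6-fluorophenyl]ethan-1-one, via aryllithium 5 (not isolated)
Conditions: n-BuLi (1.05 equiv), THF, −78 °C; 4 (1.2 equiv), −78 → −40 °C; aq NH4Cl at −40 °C
Reagents that add atoms: none
Why: Bromine–lithium exchange at −78 °C (below the temperature at which the ortho-fluoroaryllithium loses LiF) is followed by Weinreb ketone synthesis, the N,O-chelated tetrahedral adduct preventing over-addition until the quench.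

**Step 4**
Reactants: 6 1-[2,4-bis(benzyloxy)-6-fluorophenyl]ethan-1-one
Product: 8 2-bromo-1-[2,4-bis(benzyloxy)-6-fluorophenyl]ethan-1-one, via silyl enol ether 7 (not isolated)
Conditions: LiN(SiMe3)2 (1.1 equiv), THF, −78 °C; Me3SiCl (1.2 equiv); NBS (1.05 equiv), −78 → 0 °C
Reagents that add atoms: N-bromosuccinimide, O=C1CCC(=O)N1Br
Why: Regiospecific α-bromination of a ketone by way of its trimethylsilyl enol ether, which reacts with NBS far faster than the alkoxy-rich arene does, so that ring bromination is avoided.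

**Step 5**
Reactants: 6 1-[2,4-bis(benzyloxy)-6-fluorophenyl]ethan-1-one; 8 2-bromo-1-[2,4-bis(benzyloxy)-6-fluorophenyl]ethan-1-one
Product: 9 1,4-bis[2,4-bis(benzyloxy)-6-fluorophenyl]butane-1,4-dione
Conditions: ZnCl2 (2.0 equiv), Et2NH (1.5 equiv), t-BuOH (1.5 equiv), toluene, rt; then 6 (1.3 equiv) and 8 (1.0 equiv), rt
Reagents that add atoms: none
Why: Zinc-enolate coupling of a methyl ketone with an α-bromo ketone, in which the zinc enolate of 6 is alkylated at the CH2Br carbon of 8 either directly (SN2) or by aldol addition, 1,3-elimination to a zinc cyclopropanolate and ring opening, both paths giving the same symmetrical 1,4-diketone from one molecule of each partner.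

**Step 6**
Reactants: 9 1,4-bis[2,4-bis(benzyloxy)-6-fluorophenyl]butane-1,4-dione; 10 4-methoxybenzaldehyde
Product: 13 (2S)-1,4-bis[2,4-bis(benzyloxy)-6-fluorophenyl]-2-[(S)-hydroxy(4-methoxyphenyl)methyl]butane-1,4-dione, via Z-enol borinate 11 (not isolated), via boron aldolate 12 (not isolated)
Conditions: 9 (1.5 equiv), (−)-Ipc2BOTf [from (+)-α-pinene] (1.0 equiv), i-Pr2NEt, CH2Cl2, −78 °C; 10 (1.0 equiv), −78 → −20 °C; MeOH, pH 7 buffer, H2O2, 0 °C
Reagents that add atoms: none
Why: In this enantioselective boron aldol reaction, soft enolisation gives the Z-enol borinate, which adds to the Si face of the aldehyde through a chair Zimmerman–Traxler transition state under control of the Ipc ligands, setting C2 (S) and the syn C3 centre, while the excess of 9 favours mono-aldol and unreacted 9 is recycled.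

**Step 7**
Reactants: 13 (2S)-1,4-bis[2,4-bis(benzyloxy)-6-fluorophenyl]-2-[(S)-hydroxy(4-methoxyphenyl)methyl]butane-1,4-dione
Product: 15 (2S,3R)-5,7-bis(benzyloxy)-3-{2-[2,4-bis(benzyloxy)-6-fluorophenyl]-2-oxoethyl}-2-(4-methoxyphenyl)chroman-4-one, via cis-flavanone 14 (not isolated)
Conditions: Cs2CO3 (1.5 equiv), DMF, 0 °C → rt
Reagents that add atoms: none
Why: Intramolecular SNAr (addition–elimination, formally 6-endo-trig at C8a with the charge relayed through C4a to the C4 ketone) of the carbinol oxygen at the fluorinated carbon ortho to the nearer ketone closes ring C as a six- and not a seven-membered ring, and the carbonate then equilibrates the enolisable C3 to the diequatorial 2,3-trans isomer while C2 is not touched.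

**Step 8**
Reactants: 15 (2S,3R)-5,7-bis(benzyloxy)-3-{2-[2,4-bis(benzyloxy)-6-fluorophenyl]-2-oxoethyl}-2-(4-methoxyphenyl)chroman-4-one; 16 4-(benzyloxy)benzaldehyde
Product: 20 (2S,3R)-5,7-bis(benzyloxy)-3-{(2S,3S)-5,7-bis(benzyloxy)-2-[4-(benzyloxy)phenyl]-4-oxochroman-3-yl}-2-(4-methoxyphenyl)chroman-4-one, via Z-enol borinate 17 (not isolated), via boron aldolate 18 (not isolated), via potassium aldolate 19 (not isolated)
Conditions: Ipc2BOTf (1.3 equiv; enantiomer chosen for the 2''S configuration), i-Pr2NEt, CH2Cl2, −78 °C; 16 (1.2 equiv), −78 → −25 °C; KOt-Bu (2.1 equiv per boron), THF, −78 → −10 °C; aq NH4Cl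
Reagents that add atoms: none
Why: Proposed new method: soft enolisation of the C4'' ketone of 15 at C3''H2 gives Z-enol borinate 17, which adds to 16 through a chair Zimmerman–Traxler transition state (C3''–C2'' bond) to give boron aldolate 18; tert-butoxide then binds boron and the borate sheds the less basic β-keto alkoxide 19, whose oxygen adds to C8a'' and expels fluoride (O1''–C8a'' bond), the ortho C4'' carbonyl taking up the charge of the Meisenheimer adduct. The closest known reaction types are the Ipc2B-mediated syn-aldol of aryl alkyl ketones and the base-mediated intramolecular SNAr of a β-hydroxy ketone onto an ortho-fluoroaryl ketone (steps 6 and 7); their coupling in one flask through alkoxide exchange at boron is the untested part, argued from the irreversible loss of KF that drains the borate equilibrium. Ring C'' closes by addition–elimination at the sp2 carbon C8a'', the only carbon–fluorine site left in 15, and since the C4a''=C8a'' bond that relays the charge to the C4'' carbonyl lies inside the new ring the addition is formally 6-endo-trig. C2'' (S) is set by the Ipc ligands, which steer the enolate to the Si face of 16, and C3'' (S, syn) by the Z enolate geometry in the chair; the substrate should be matched, because with C3–H eclipsing the enol double bond (A(1,3) strain) the anisyl-bearing C2 blocks the other enolate face. The step needs enolisation at C3''H2 and not at the methine C3–H of unit 1, which the bulk of Ipc2BOTf and i-Pr2NEt should secure, and ring closure faster than retro-aldol or β-elimination in unit 1, which low temperature, the potassium counter-ion and a minimal excess of alkoxide are meant to secure. The cis relation C2''/C3'' is harmless because C3'' is corrected in step 9.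

**Step 9**
Reactants: 20 (2S,3R)-5,7-bis(benzyloxy)-3-{(2S,3S)-5,7-bis(benzyloxy)-2-[4-(benzyloxy)phenyl]-4-oxochroman-3-yl}-2-(4-methoxyphenyl)chroman-4-one
Product: 21 (2S,3R)-5,7-bis(benzyloxy)-3-{(2S,3R)-5,7-bis(benzyloxy)-2-[4-(benzyloxy)phenyl]-4-oxochroman-3-yl}-2-(4-methoxyphenyl)chroman-4-one
Conditions: DBU (0.2 equiv), CH2Cl2, rt
Reagents that add atoms: none
Why: Amidine-catalysed enolisation toward C3'' should equilibrate the cis-2'',3'' ring to the diequatorial trans ring (thermodynamic control), C2 and C2'' being non-enolisable and unit 1 already at its trans minimum.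

**Step 10**
Reactants: 21 (2S,3R)-5,7-bis(benzyloxy)-3-{(2S,3R)-5,7-bis(benzyloxy)-2-[4-(benzyloxy)phenyl]-4-oxochroman-3-yl}-2-(4-methoxyphenyl)chroman-4-one
Product: 22 (2S,3R)-3-[(2S,3R)-5,7-dihydroxy-2-(4-hydroxyphenyl)-4-oxochroman-3-yl]-5,7-dihydroxy-2-(4-methoxyphenyl)chroman-4-one
Conditions: H2 (1 atm), 10% Pd/C, THF–MeOH, rt
Reagents that add atoms: none
Why: Catalytic hydrogenolysis should cleave the five benzyl aryl ethers under neutral conditions that leave the aryl methyl ether, both ketones and the four stereocentres untouched.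

**Compound list**

1 | 5-fluorobenzene-1,3-diol | Oc1cc(O)cc(F)c1 | starting material
2 | 1,3-bis(benzyloxy)-5-fluorobenzene | Fc1cc(OCc2ccccc2)cc(OCc2ccccc2)c1 | intermediate
3 | 1,5-bis(benzyloxy)-2-bromo-3-fluorobenzene | Fc1cc(OCc2ccccc2)cc(OCc2ccccc2)c1Br | intermediate
4 | N-methoxy-N-methylacetamide | CC(=O)N(C)OC | starting material
5 | [2,4-bis(benzyloxy)-6-fluorophenyl]lithium (not isolated) | [Li]c1c(F)cc(OCc2ccccc2)cc1OCc1ccccc1 | intermediate
6 | 1-[2,4-bis(benzyloxy)-6-fluorophenyl]ethan-1-one | CC(=O)c1c(F)cc(OCc2ccccc2)cc1OCc1ccccc1 | intermediate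
7 | {[1-(2,4-bis(benzyloxy)-6-fluorophenyl)ethenyl]oxy}trimethylsilane (not isolated) | C=C(O[Si](C)(C)C)c1c(F)cc(OCc2ccccc2)cc1OCc1ccccc1 | intermediate
8 | 2-bromo-1-[2,4-bis(benzyloxy)-6-fluorophenyl]ethan-1-one | O=C(CBr)c1c(F)cc(OCc2ccccc2)cc1OCc1ccccc1 | intermediate
9 | 1,4-bis[2,4-bis(benzyloxy)-6-fluorophenyl]butane-1,4-dione | O=C(CCC(=O)c1c(F)cc(OCc2ccccc2)cc1OCc1ccccc1)c1c(F)cc(OCc2ccccc2)cc1OCc1ccccc1 | intermediate
10 | 4-methoxybenzaldehyde | COc1ccc(C=O)cc1 | starting material
11 | (Z)-1,4-bis[2,4-bis(benzyloxy)-6-fluorophenyl]-4-[(diisopinocampheylboryl)oxy]but-3-en-1-one (not isolated) | O=C(C/C=C(\OB([C@@H]1C[C@@H]2C[C@H]([C@H]1C)C2(C)C)[C@@H]1C[C@@H]2C[C@H]([C@H]1C)C2(C)C)c1c(F)cc(OCc2ccccc2)cc1OCc1ccccc1)c1c(F)cc(OCc2ccccc2)cc1OCc1ccccc1 | intermediate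
12 | O-(diisopinocampheylboryl) derivative of aldol 13 (not isolated) | COc1ccc([C@@H](OB([C@@H]2C[C@@H]3C[C@H]([C@H]2C)C3(C)C)[C@@H]2C[C@@H]3C[C@H]([C@H]2C)C3(C)C)[C@H](CC(=O)c2c(F)cc(OCc3ccccc3)cc2OCc2ccccc2)C(=O)c2c(F)cc(OCc3ccccc3)cc2OCc2ccccc2)cc1 | intermediate
13 | (2S)-1,4-bis[2,4-bis(benzyloxy)-6-fluorophenyl]-2-[(S)-hydroxy(4-methoxyphenyl)methyl]butane-1,4-dione | COc1ccc([C@@H](O)[C@H](CC(=O)c2c(F)cc(OCc3ccccc3)cc2OCc2ccccc2)C(=O)c2c(F)cc(OCc3ccccc3)cc2OCc2ccccc2)cc1 | intermediate
14 | (2S,3S)-5,7-bis(benzyloxy)-3-{2-[2,4-bis(benzyloxy)-6-fluorophenyl]-2-oxoethyl}-2-(4-methoxyphenyl)chroman-4-one (2,3-cis; not isolated) | COc1ccc([C@H]2Oc3cc(OCc4ccccc4)cc(OCc4ccccc4)c3C(=O)[C@H]2CC(=O)c2c(F)cc(OCc3ccccc3)cc2OCc2ccccc2)cc1 | intermediate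
15 | (2S,3R)-5,7-bis(benzyloxy)-3-{2-[2,4-bis(benzyloxy)-6-fluorophenyl]-2-oxoethyl}-2-(4-methoxyphenyl)chroman-4-one (2,3-trans) | COc1ccc([C@H]2Oc3cc(OCc4ccccc4)cc(OCc4ccccc4)c3C(=O)[C@@H]2CC(=O)c2c(F)cc(OCc3ccccc3)cc2OCc2ccccc2)cc1 | intermediate
16 | 4-(benzyloxy)benzaldehyde | O=Cc1ccc(OCc2ccccc2)cc1 | starting material
17 | Z-enol diisopinocampheylborinate of 15 at C3''=C4'' (not isolated; hand of the Ipc groups not drawn here or in 18) | COc1ccc([C@H]2Oc3cc(OCc4ccccc4)cc(OCc4ccccc4)c3C(=O)[C@@H]2/C=C(\OB(C2CC3CC(C2C)C3(C)C)C2CC3CC(C2C)C3(C)C)c2c(F)cc(OCc3ccccc3)cc2OCc2ccccc2)cc1 | intermediate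
18 | (2''S,3''S)-syn diisopinocampheylboron aldolate from 17 and 16 (not isolated) | COc1ccc([C@H]2Oc3cc(OCc4ccccc4)cc(OCc4ccccc4)c3C(=O)[C@@H]2[C@@H]([C@H](OB(C2CC3CC(C2C)C3(C)C)C2CC3CC(C2C)C3(C)C)c2ccc(OCc3ccccc3)cc2)C(=O)c2c(F)cc(OCc3ccccc3)cc2OCc2ccccc2)cc1 | intermediate
19 | potassium salt of the (2''S,3''S)-syn aldol (not isolated) | COc1ccc([C@H]2Oc3cc(OCc4ccccc4)cc(OCc4ccccc4)c3C(=O)[C@@H]2[C@@H]([C@H]([O-])c2ccc(OCc3ccccc3)cc2)C(=O)c2c(F)cc(OCc3ccccc3)cc2OCc2ccccc2)cc1.[K+] | intermediate
20 | (2S,3R)-5,7-bis(benzyloxy)-3-{(2S,3S)-5,7-bis(benzyloxy)-2-[4-(benzyloxy)phenyl]-4-oxochroman-3-yl}-2-(4-methoxyphenyl)chroman-4-one (unit 1 trans, unit 2 cis) | COc1ccc([C@H]2Oc3cc(OCc4ccccc4)cc(OCc4ccccc4)c3C(=O)[C@@H]2[C@@H]2C(=O)c3c(OCc4ccccc4)cc(OCc4ccccc4)cc3O[C@@H]2c2ccc(OCc3ccccc3)cc2)cc1 | intermediate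
21 | (2S,3R)-5,7-bis(benzyloxy)-3-{(2S,3R)-5,7-bis(benzyloxy)-2-[4-(benzyloxy)phenyl]-4-oxochroman-3-yl}-2-(4-methoxyphenyl)chroman-4-one (both units trans) | COc1ccc([C@H]2Oc3cc(OCc4ccccc4)cc(OCc4ccccc4)c3C(=O)[C@@H]2[C@H]2C(=O)c3c(OCc4ccccc4)cc(OCc4ccccc4)cc3O[C@@H]2c2ccc(OCc3ccccc3)cc2)cc1 | intermediate
22 | (2S,3R)-3-[(2S,3R)-5,7-dihydroxy-2-(4-hydroxyphenyl)-4-oxochroman-3-yl]-5,7-dihydroxy-2-(4-methoxyphenyl)chroman-4-one | COc1ccc([C@H]2Oc3cc(O)cc(O)c3C(=O)[C@@H]2[C@H]2C(=O)c3c(O)cc(O)cc3O[C@@H]2c2ccc(O)cc2)cc1 | target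

**Step count and risks**

Total step count: 10. Longest linear sequence: 10 steps (1 → 22).

Steps most likely to fail:

Step 8 (Proposed new method). The release of the aldolate from boron by tert-butoxide may be slower than retro-aldol cleavage or than deprotonation at C3 of unit 1, which leads to ring-opening by β-elimination of the ring oxygen. The facial preferences of reagent and substrate may also oppose each other and erode diastereoselectivity. The fallback uses known chemistry and sets out from 15 and 16. The same Ipc2BOTf aldol is run but worked up oxidatively (MeOH, pH 7 buffer, H2O2), so that the syn aldol (2S,3R)-5,7-bis(benzyloxy)-3-{(2S,3S)-1-[2,4-bis(benzyloxy)-6-fluorophenyl]-3-[4-(benzyloxy)phenyl]-3-hydroxy-1-oxopropan-2-yl}-2-(4-methoxyphenyl)chroman-4-one F1 is isolated and freed from diastereomers. F1 is then closed in a separate operation with Cs2CO3 in DMF, as 13 is in step 7 (intramolecular SNAr by way of 20 with concurrent equilibration of C3''), and the route is rejoined at 21.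

Step 7. Ring closure on the alkoxy-rich arene may be slow enough for retro-aldol cleavage, dehydration of the β-hydroxy ketone, or reversible β-elimination of the ring oxygen (loss of C2 configuration) to compete under stoichiometric carbonate. The fallback sets out from 13. Silylation (Et3SiCl, imidazole, DMF) should give (2S)-1,4-bis[2,4-bis(benzyloxy)-6-fluorophenyl]-2-[(S)-(4-methoxyphenyl)(triethylsilyloxy)methyl]butane-1,4-dione F2. Catalytic fluoride (CsF, 18-crown-6, THF, 0 °C) then unmasks the alkoxide only transiently in a desilylative SNAr, in which the fluoride expelled from C8a carries the chain and no stoichiometric base is present, to give cis-flavanone 14. Brief treatment with DBU (0.2 equiv, CH2Cl2) equilibrates C3, and the route is rejoined at 15.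

Step 6. Enantioselectivity with an electron-rich aromatic aldehyde may be low, the facial sense may be the opposite of the one assumed, and bis-aldol may form statistically. The fallback sets out from 9. Soft-enolisation C-acylation (MgBr2·OEt2, i-Pr2NEt, CH2Cl2) with 4-methoxybenzoyl chloride should give 1,4-bis[2,4-bis(benzyloxy)-6-fluorophenyl]-2-(4-methoxybenzoyl)butane-1,4-dione F3. Noyori asymmetric transfer hydrogenation with RuCl[(S,S)-TsDPEN](p-cymene) in HCO2H/Et3N should reduce only the unhindered 4-methoxybenzoyl ketone (the two di-ortho-substituted aroyl groups are twisted and shielded), with dynamic kinetic resolution at the acidic C2. This should give 1,4-bis[2,4-bis(benzyloxy)-6-fluorophenyl]-2-[(S)-hydroxy(4-methoxyphenyl)methyl]butane-1,4-dione (either C2 epimer) F4. Under the conditions of step 7, F4 closes ring C and C3 equilibrates, so the route is rejoined at 15.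

**Further compounds**

F1 | step 8 | (2S,3R)-5,7-bis(benzyloxy)-3-{(2S,3S)-1-[2,4-bis(benzyloxy)-6-fluorophenyl]-3-[4-(benzyloxy)phenyl]-3-hydroxy-1-oxopropan-2-yl}-2-(4-methoxyphenyl)chroman-4-one | COc1ccc([C@H]2Oc3cc(OCc4ccccc4)cc(OCc4ccccc4)c3C(=O)[C@@H]2[C@@H]([C@H](O)c2ccc(OCc3ccccc3)cc2)C(=O)c2c(F)cc(OCc3ccccc3)cc2OCc2ccccc2)cc1
F2 | step 7 | (2S)-1,4-bis[2,4-bis(benzyloxy)-6-fluorophenyl]-2-[(S)-(4-methoxyphenyl)(triethylsilyloxy)methyl]butane-1,4-dione | COc1ccc([C@@H](O[Si](CC)(CC)CC)[C@H](CC(=O)c2c(F)cc(OCc3ccccc3)cc2OCc2ccccc2)C(=O)c2c(F)cc(OCc3ccccc3)cc2OCc2ccccc2)cc1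
F3 | step 6 | 1,4-bis[2,4-bis(benzyloxy)-6-fluorophenyl]-2-(4-methoxybenzoyl)butane-1,4-dione | COc1ccc(C(=O)C(CC(=O)c2c(F)cc(OCc3ccccc3)cc2OCc2ccccc2)C(=O)c2c(F)cc(OCc3ccccc3)cc2OCc2ccccc2)cc1
F4 | step 6 | 1,4-bis[2,4-bis(benzyloxy)-6-fluorophenyl]-2-[(S)-hydroxy(4-methoxyphenyl)methyl]butane-1,4-dione (C2 unassigned) | COc1ccc([C@@H](O)C(CC(=O)c2c(F)cc(OCc3ccccc3)cc2OCc2ccccc2)C(=O)c2c(F)cc(OCc3ccccc3)cc2OCc2ccccc2)cc1
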